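**Retrosynthetic overview**
1. Hidden symmetry: remove the C9 hydroxyl, cut C4a–C5 and read the dienone carbonyl C4'=O as an aryl methyl ether. The target then becomes the C2-symmetric lignan (2R,3R)-2,3-dimethyl-1,4-bis(3,4,5-trimethoxyphenyl)butane. The spiro atom C5 is not a stereocenter, because its two dienone arms C2' and C6' are alike.
2. Key disconnection C4a–C5: oxidative, demethylative dearomatization of one of the two homotopic trimethoxyphenyl rings. It closes the seven-membered ring C4a–C5–C6–C7–C8–C9–C9a and creates quaternary C5 and the 3',5'-dimethoxycyclohexa-2',5'-dien-4'-one in one operation. This is the only ring-forming step.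
3. C9–O is installed last by C–H functionalization. The dearomatization turns C6 from benzylic into neopentyl and removes ring B as a nucleophile, so C9–H2 is the only benzylic site left. Capture of its cation trans to the C8 methyl group sets C9 by substrate control.
4. C7 and C8 (trans-dimethyl) are set together in one auxiliary-controlled oxidative enolate homocoupling. Reduction, tosylation and a twofold Cu-catalysed arylation with a single aryl building block follow.

Key step: step 5

Remark on the chemistry: benzo[7]annulene numbering is used (C5 = spiro atom = C1' of the dienone, then C6H2, C7, C8, C9, C9a, C1–C4, C4a). Ring A stays aromatic and ring B becomes the dienone (C4' = carbonyl carbon). The carbonyl oxygen of the dienone is assumed to come from water (addition to C4', loss of methanol).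

Step 1
Reactants: 1 (R)-4-benzyl-3-propionyloxazolidin-2-one (two molecules)
Product: 3 (2S,3S)-1,4-bis[(4R)-4-benzyl-2-oxooxazolidin-3-yl]-2,3-dimethylbutane-1,4-dione, via lithium Z-enolate 2 (not isolated)
Conditions: LDA (1.05 equiv), THF, −78 °C; then anhydrous CuCl2 (1.1 equiv), DMF–THF, −78 → 0 °C
Reagents that add atoms: none
Why: Cu(II)-mediated oxidative enolate homocoupling of an N-acyloxazolidinone, in which each chelated Z-enolate should bond on the face opposite to its benzyl group, so that C7 and C8 are set together as the C2-symmetric (S,S) pair and the unlike diastereomer can be removed by crystallization.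

Step 2
Reactants: 3 (2S,3S)-bis-imide
Product: 4 (2S,3S)-2,3-dimethylbutane-1,4-diol
Conditions: LiBH4, MeOH (additive), THF, 0 °C → rt; aqueous work-up
Reagents that add atoms: none
Why: Reductive cleavage of N-acyloxazolidinones with LiBH4 should give the primary alcohols without epimerizing the α-carbons and should return the auxiliary.

Step 3
Reactants: 4 (2S,3S)-2,3-dimethylbutane-1,4-diol
Product: 5 (2S,3S)-2,3-dimethylbutane-1,4-diyl bis(4-methylbenzenesulfonate)
Conditions: TsCl (2.6 equiv), pyridine, 0 °C
Reagents that add atoms: 4-toluenesulfonyl chloride (TsCl), Cc1ccc(cc1)S(=O)(=O)Cl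
Why: Standard sulfonylation of two primary alcohols, in which excess TsCl at low temperature should outrun cyclization of the monotosylate to the tetrahydrofuran.

Step 4
Reactants: 5 (2S,3S)-ditosylate; 6 5-bromo-1,2,3-trimethoxybenzene (2.6 equiv)
Product: 8 (2R,3R)-2,3-dimethyl-1,4-bis(3,4,5-trimethoxyphenyl)butane, via arylmagnesium bromide 7 (not isolated)
Conditions: 6, Mg, THF, reflux; then 5, Li2CuCl4 (5 mol %), THF, −10 °C → rt
Reagents that add atoms: none
Why: Kochi-type copper-catalysed coupling of an aryl Grignard reagent with primary tosylates, in which the stereocenters are β to the reacting carbons and stay untouched, so the change of descriptor from S to R reflects only the CIP priorities.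

Step 5
Reactants: 8 (2R,3R)-2,3-dimethyl-1,4-bis(3,4,5-trimethoxyphenyl)butane
Product: 10 (7R,8R)-2,3,3',4,5'-pentamethoxy-7,8-dimethyl-6,7,8,9-tetrahydrospiro[benzo[7]annulene-5,1'-cyclohexa[2,5]dien]-4'-one, via spiro oxocarbenium ion 9 (not isolated)
Conditions: PhI(OCOCF3)2 (1.05 equiv), H2O (10 equiv), (CF3)2CHOH–CH2Cl2 (1:1), 0.02 M, −20 °C, short time; then aq. NaHCO3
Reagents that add atoms: water, O
Why: PIFA in the fluoroalcohol removes one electron from one trimethoxyphenyl ring of 8, the ortho carbon of the other ring (future C4a, ortho to the C4 and para to the C2 methoxy group) bonds to the alkyl-bearing ipso carbon (future C5), and a second one-electron oxidation with loss of the arenium proton restores ring A and leaves ring B as the O-methyl oxocarbenium ion 9, to whose C4' water adds with loss of methanol to give the neutral dienone. The closest known reaction type is the non-phenolic oxidative aryl–aryl coupling in its ipso (spiro) mode, which is known to give cross-conjugated dienones with loss of the para O-methyl group from benzylisoquinolines and from 1,4-diarylbutanes, and whose phenolic variant with the same reagent closes this very ring size. The single ring closed is the seven-membered carbocycle C4a–C5–C6–C7–C8–C9–C9a, by a 7-exo-trig attack with respect to ring B, and the same bond makes quaternary C5 and turns flat ring B into the 3',5'-dimethoxydienone. No new stereocenter arises, because C5 carries two constitutionally identical arms (C2' and C6'), C7 and C8 are not touched, and the two rings of 8 are homotopic under its C2 axis, so either choice of the ring that is dearomatized gives the same compound and the desymmetrization needs no selectivity. The step needs spiro (seven-ring) instead of ortho–ortho (eight-ring) bonding and capture of 9 by water before its electron-rich aryl group migrates from C5 to C2'/C6': the first is secured by the smaller ring and by the C4' methoxy group, which stabilizes only the ipso adduct as an oxocarbenium ion, the second by the water present from the start, the low temperature, the short time and the basic quench. Overoxidation should be slow, because 10 holds a single donor arene next to an electron-poor dienone and only a slight excess of oxidant is used.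

Step 6
Reactants: 10 (7R,8R)-spirodienone
Product: 12 (7R,8S,9R)-2,3,3',4,5'-pentamethoxy-7,8-dimethyl-4'-oxo-6,7,8,9-tetrahydrospiro[benzo[7]annulene-5,1'-cyclohexa[2,5]dien]-9-yl acetate, via C9 benzylic cation 11 (not isolated)
Conditions: DDQ (1.3 equiv), AcOH–CH2Cl2 (1:4), rt → 40 °C
Reagents that add atoms: acetic acid, CC(=O)O
Why: Benzylic C–H acetoxylation by hydride abstraction with DDQ, known for para-alkoxy alkylarenes: C9–H2 is the only benzylic position left in 10 (C6 is now neopentyl), cation 11 is stabilized by the para C3 methoxy group and can no longer be trapped by ring B, and acetic acid should add to the face opposite to the C8 methyl group and remote from the pseudoaxial C2'–H arm of the dienone, which gives the all-trans, all-pseudoequatorial (9R) acetate that is also favoured if ionization is reversible and that resists a second hydride abstraction.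

Step 7
Reactants: 12 (7R,8S,9R)-acetate
Product: 13 (7R,8S,9R)-9-hydroxy-2,3,3',4,5'-pentamethoxy-7,8-dimethyl-6,7,8,9-tetrahydrospiro[benzo[7]annulene-5,1'-cyclohexa[2,5]dien]-4'-one (CNP0288561.1)
Conditions: K2CO3 (0.2 equiv), MeOH, 0 °C → rt
Reagents that add atoms: none
Why: Zemplén-type base-catalysed transesterification cleaves the acyl–oxygen bond, so C9 keeps its configuration, and the 4,4-disubstituted dienone has no enolizable hydrogen and should tolerate catalytic carbonate in methanol.

**Compound list**
1 | (R)-4-benzyl-3-propionyloxazolidin-2-one | CCC(=O)N1[C@H](Cc2ccccc2)COC1=O | starting material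
2 | lithium (Z)-enolate of 1 | [Li+].C/C=C(\[O-])N1[C@H](Cc2ccccc2)COC1=O | intermediate
3 | (2S,3S)-1,4-bis[(4R)-4-benzyl-2-oxooxazolidin-3-yl]-2,3-dimethylbutane-1,4-dione | C[C@H](C(=O)N1[C@H](Cc2ccccc2)COC1=O)[C@H](C)C(=O)N1[C@H](Cc2ccccc2)COC1=O | intermediate
4 | (2S,3S)-2,3-dimethylbutane-1,4-diol | C[C@H](CO)[C@H](C)CO | intermediate
5 | (2S,3S)-2,3-dimethylbutane-1,4-diyl bis(4-methylbenzenesulfonate) | C[C@H](COS(=O)(=O)c1ccc(C)cc1)[C@H](C)COS(=O)(=O)c1ccc(C)cc1 | intermediate
6 | 5-bromo-1,2,3-trimethoxybenzene | COc1cc(Br)cc(OC)c1OC | starting material
7 | (3,4,5-trimethoxyphenyl)magnesium bromide | COc1cc([Mg]Br)cc(OC)c1OC | intermediate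
8 | (2R,3R)-2,3-dimethyl-1,4-bis(3,4,5-trimethoxyphenyl)butane | C[C@H](Cc1cc(OC)c(OC)c(OC)c1)[C@H](C)Cc1cc(OC)c(OC)c(OC)c1 | intermediate
9 | O-methyl oxocarbenium ion of 10 (methyl on the C4' oxygen) | COC1=CC2(C=C(OC)C1=[O+]C)C[C@@H](C)[C@H](C)Cc1cc(OC)c(OC)c(OC)c12 | intermediate
10 | (7R,8R)-2,3,3',4,5'-pentamethoxy-7,8-dimethyl-6,7,8,9-tetrahydrospiro[benzo[7]annulene-5,1'-cyclohexa[2,5]dien]-4'-one | COC1=CC2(C=C(OC)C1=O)C[C@@H](C)[C@H](C)Cc1cc(OC)c(OC)c(OC)c12 | intermediate
11 | C9 benzylic cation derived from 10 | COC1=CC2(C=C(OC)C1=O)C[C@@H](C)[C@H](C)[CH+]c1cc(OC)c(OC)c(OC)c12 | intermediate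
12 | (7R,8S,9R)-2,3,3',4,5'-pentamethoxy-7,8-dimethyl-4'-oxo-6,7,8,9-tetrahydrospiro[benzo[7]annulene-5,1'-cyclohexa[2,5]dien]-9-yl acetate | COC1=CC2(C=C(OC)C1=O)C[C@@H](C)[C@H](C)[C@@H](OC(C)=O)c1cc(OC)c(OC)c(OC)c12 | intermediate
13 | (7R,8S,9R)-9-hydroxy-2,3,3',4,5'-pentamethoxy-7,8-dimethyl-6,7,8,9-tetrahydrospiro[benzo[7]annulene-5,1'-cyclohexa[2,5]dien]-4'-one | COC1=CC2(C=C(OC)C1=O)C[C@@H](C)[C@H](C)[C@@H](O)c1cc(OC)c(OC)c(OC)c12 | target

Total step count: 7. Longest linear sequence: 7 steps (1 → 13).

**Steps most likely to fail**

Step 5.
- What may go wrong: the electron-rich aryl group of the O-methylated cation may migrate (ring expansion to the eight-membered biaryl) before water captures it. The rings may couple directly ortho–ortho. Water may attack the radical cation at the ipso carbon.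
- Fallback, setting out from 8: the central methoxy group of one ring is cleaved by chelation-directed demethylation (AlCl3, 1 equiv, CH2Cl2, 0 °C → rt). The rings are homotopic, so only one monophenol can form, and unreacted 8 is recycled. This gives 4-[(2R,3R)-2,3-dimethyl-4-(3,4,5-trimethoxyphenyl)butyl]-2,6-dimethoxyphenol F1.
- Phenolic oxidative dearomatization of F1 (PIFA, CF3CH2OH, solid NaHCO3, −40 °C) places the positive charge at the para carbon of a phenoxenium species. That species collapses directly to the neutral dienone, so no O-methyl cation is formed. The fallback returns to the route at 10.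

Step 6.
- What may go wrong: the cation may lose the C8 hydrogen (elimination to the styrene), facial selectivity in its capture may be poor, or hydride abstraction from the 1,2,3-trimethoxyarene may be sluggish.
- Fallback, setting out from 10: biocatalytic benzylic hydroxylation with a cytochrome P450 monooxygenase (an engineered bacterial panel or a lignan-hydroxylating plant enzyme, O2, NADPH recycling).
- Hydrogen abstraction and oxygen rebound occur with retention at the pro-R hydrogen of C9. The face is then controlled by the active site instead of the substrate, and no free cation forms. The fallback skips 12 and returns at 13. New compounds on this way: none F0.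

Step 1.
- What may go wrong: diastereoselection in the radical-type dimerization may be poor, α-chlorination may compete, and the imide enolate may decompose.
- Fallback, setting out from 6: twofold Heck arylation of commercial 2,3-dimethylbuta-1,3-diene (Pd(OAc)2, P(o-tol)3, Et3N, MeCN, 100 °C) gives (1E,3E)-2,3-dimethyl-1,4-bis(3,4,5-trimethoxyphenyl)buta-1,3-diene F2.
- Catalyst-controlled asymmetric hydrogenation of both trisubstituted styrene-type double bonds follows, with a cationic iridium phosphinooxazoline catalyst (H2, CH2Cl2). The ligand enantiomer is chosen for the (R,R) product.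
- This sets C7 and C8 in one operation, with statistical amplification of the enantiomeric purity in the C2-symmetric product. The fallback returns at 8 and replaces steps 1–4.

**Further compounds**
F1 | step 5 | 4-[(2R,3R)-2,3-dimethyl-4-(3,4,5-trimethoxyphenyl)butyl]-2,6-dimethoxyphenol | C[C@H](Cc1cc(OC)c(O)c(OC)c1)[C@H](C)Cc1cc(OC)c(OC)c(OC)c1
F0 | step 6 | none | none
F2 | step 1 | (1E,3E)-2,3-dimethyl-1,4-bis(3,4,5-trimethoxyphenyl)buta-1,3-diene | COc1cc(/C=C(\C)/C(C)=C/c2cc(OC)c(OC)c(OC)c2)cc(OC)c1OC
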